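**Retrosynthetic overview**
- The target is traced back, through hydrogenolysis of four benzyl ethers and a hydroxyl-directed alkene hydrogenation, to a tetra-O-benzyl 6-[(E)-(2-hydroxy-2,6,6-trimethylcyclohexylidene)methyl]luteolin.
- Key disconnection: the bond between cyclohexane C1 (the CH that carries the CH2 to flavone C6) and cyclohexane C2 (the C(OH)CH3 carbon) is opened to an aryl alkyne and a methyl ketone, joined by an enantioselective nickel-catalysed reductive alkyne–ketone cyclization.
- Enabling feature: cyclohexane C1 bears the benzylic carbon on flavone C6 and lies between carbinol carbon C2 and the hydrogen-free C6(CH3)2. The ArCH2–C1–C2(OH) unit is therefore the reduced form of an ArC≡C/O=C coupling product, and the propargylic carbon of the precursor cannot isomerize.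
- The alkynone comes from a Sonogashira coupling of 6-iodo-tetra-O-benzylluteolin (luteolin: benzylation, chelation-directed C6 iodination) with a 3,3-dimethyl alkyne (isobutyronitrile alkylation, reduction, Ohira–Bestmann homologation).
- Ring order: rings A, B and C of the flavone come intact from luteolin; the cyclohexane is the only ring formed (step 9), and its second stereocenter follows in step 11.

Key step: step 9

Assumption: for the chiral ligand in step 9, the enantiomer that gives the (S)-carbinol is meant, and both enantiomers are equally available.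

**Route**

Step 1
Reactants: 1 luteolin
Product: 2 7-(benzyloxy)-2-[3,4-bis(benzyloxy)phenyl]-5-hydroxy-4H-chromen-4-one
Conditions: BnBr (3.3 equiv), K2CO3 (3.5 equiv), DMF, rt
Reagents that add atoms: benzyl bromide, BrCc1ccccc1
Why: Williamson ether synthesis: the 5-OH is tied to the C4 carbonyl by a hydrogen bond and is the least nucleophilic phenol, so the 7-, 3'- and 4'-OH groups should be benzylated selectively.

Step 2
Reactants: 2 7-(benzyloxy)-2-[3,4-bis(benzyloxy)phenyl]-5-hydroxy-4H-chromen-4-one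
Product: 3 7-(benzyloxy)-2-[3,4-bis(benzyloxy)phenyl]-5-hydroxy-6-iodo-4H-chromen-4-one
Conditions: BnMe3N·ICl2 (1.1 equiv), CaCO3 (1.5 equiv), CH2Cl2/MeOH, rt
Reagents that add atoms: benzyltrimethylammonium dichloroiodate, C[N+](C)(C)Cc1ccccc1.Cl[I-]Cl
Why: Electrophilic aromatic iodination: the free, chelated 5-OH directs the iodonium reagent to its ortho position C6 rather than to C8, the regiochemistry known for 5-hydroxy-7-alkoxyflavones, while CaCO3 takes up the HCl.

Step 3
Reactants: 3 7-(benzyloxy)-2-[3,4-bis(benzyloxy)phenyl]-5-hydroxy-6-iodo-4H-chromen-4-one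
Product: 4 5,7-bis(benzyloxy)-2-[3,4-bis(benzyloxy)phenyl]-6-iodo-4H-chromen-4-one
Conditions: BnBr (1.5 equiv), K2CO3 (3 equiv), DMF, 70 °C
Reagents that add atoms: benzyl bromide, BrCc1ccccc1
Why: Williamson ether synthesis under more forcing conditions: masking the hindered 5-OH prevents cyclization of an ortho-alkynylphenol to a benzofuran in step 7 and removes the acidic proton before the nickel step.

Step 4
Reactants: 5 isobutyronitrile; 6 2-(3-chloropropyl)-2-methyl-1,3-dioxolane
Product: 8 2,2-dimethyl-5-(2-methyl-1,3-dioxolan-2-yl)pentanenitrile, via lithiated isobutyronitrile 7 (not isolated)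
Conditions: LiN(iPr)2, THF, −78 °C; then 6, DMPU, −78 °C to rt
Reagents that add atoms: none
Why: Alkylation of a nitrile-stabilized carbanion (SN2 at the primary chloride) builds the quaternary carbon that will sit beside the alkyne, while the dioxolane masks the ketone from the base.

Step 5
Reactants: 8 2,2-dimethyl-5-(2-methyl-1,3-dioxolan-2-yl)pentanenitrile
Product: 10 2,2-dimethyl-5-(2-methyl-1,3-dioxolan-2-yl)pentanal, via N-aluminio aldimine 9 (not isolated)
Conditions: iBu2AlH (1.2 equiv), CH2Cl2, −78 °C; then aqueous KNaC4H4O6, wet SiO2, rt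
Reagents that add atoms: water, O
Why: Partial reduction of a nitrile: one hydride is delivered and the stable N-aluminio aldimine is hydrolysed on near-neutral work-up to the non-enolizable aldehyde, conditions the dioxolane should survive.

Step 6
Reactants: 10 2,2-dimethyl-5-(2-methyl-1,3-dioxolan-2-yl)pentanal
Product: 11 2-(4,4-dimethylhex-5-yn-1-yl)-2-methyl-1,3-dioxolane
Conditions: Ohira–Bestmann reagent (1.3 equiv), K2CO3 (2 equiv), MeOH, 0 °C to rt
Reagents that add atoms: dimethyl (1-diazo-2-oxopropyl)phosphonate, COP(=O)(OC)C(=[N+]=[N-])C(C)=O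
Why: Ohira–Bestmann (Seyferth–Gilbert) homologation: the diazophosphonate anion released by methanolysis adds to the aldehyde, which has no α-hydrogen, and the alkylidene carbene rearranges by 1,2-hydrogen shift to the terminal alkyne.

Step 7
Reactants: 4 5,7-bis(benzyloxy)-2-[3,4-bis(benzyloxy)phenyl]-6-iodo-4H-chromen-4-one; 11 2-(4,4-dimethylhex-5-yn-1-yl)-2-methyl-1,3-dioxolane
Product: 12 5,7-bis(benzyloxy)-2-[3,4-bis(benzyloxy)phenyl]-6-[3,3-dimethyl-6-(2-methyl-1,3-dioxolan-2-yl)hex-1-yn-1-yl]-4H-chromen-4-one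
Conditions: Pd(PPh3)2Cl2 (5 mol %), CuI (10 mol %), Et3N/DMF, 70 °C
Reagents that add atoms: none
Why: Sonogashira coupling: oxidative addition of zerovalent palladium into the C6–I bond, transmetalation of the copper acetylide and reductive elimination join ring A to the alkyne, as known for iodo-5,7-dialkoxyflavones with tertiary propargylic alkynes.

Step 8
Reactants: 12 5,7-bis(benzyloxy)-2-[3,4-bis(benzyloxy)phenyl]-6-[3,3-dimethyl-6-(2-methyl-1,3-dioxolan-2-yl)hex-1-yn-1-yl]-4H-chromen-4-one
Product: 13 5,7-bis(benzyloxy)-2-[3,4-bis(benzyloxy)phenyl]-6-(3,3-dimethyl-7-oxooct-1-yn-1-yl)-4H-chromen-4-one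
Conditions: 1 M aqueous HCl, THF, rt
Reagents that add atoms: water, O
Why: Acid-catalysed acetal hydrolysis frees the methyl ketone, while benzyl ethers, the aryl alkyne and the chromone should tolerate dilute aqueous acid at room temperature.

Step 9
Reactants: 13 5,7-bis(benzyloxy)-2-[3,4-bis(benzyloxy)phenyl]-6-(3,3-dimethyl-7-oxooct-1-yn-1-yl)-4H-chromen-4-one
Product: 14 5,7-bis(benzyloxy)-2-[3,4-bis(benzyloxy)phenyl]-6-{(E)-[(2S)-2,6,6-trimethyl-2-(triethylsilyloxy)cyclohexylidene]methyl}-4H-chromen-4-one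
Conditions: Ni(cod)2 (10 mol %), 3-tert-butyl-4-(2,6-dimethoxyphenyl)-2,3-dihydrobenzo[d][1,3]oxaphosphole (12 mol %, the enantiomer that delivers (S)-14), Et3SiH (3 equiv), 1,4-dioxane, rt to 40 °C, argon
Reagents that add atoms: triethylsilane, CC[SiH](CC)CC
Why: Zerovalent nickel carrying the P-stereogenic phosphine binds the alkyne and the methyl ketone and couples them by oxidative cyclization to an oxanickelacyclopentene, in which the alkyne carbon next to the quaternary centre bonds to the carbonyl carbon; σ-bond metathesis with Et3SiH puts silicon on oxygen and C–H reductive elimination releases the E-alkene and the catalyst. The closest known reaction type is the nickel-catalysed enantioselective reductive cyclization of aryl-substituted alkynones with silanes to cyclic tertiary allylic silyl ethers. The cyclohexane ring closes in the 6-exo-dig mode at the alkyne (the triple bond becomes the exocyclic double bond) and exo at the carbonyl group. The new carbinol stereocenter is set in the oxidative cyclization, where the ligand on nickel decides which face of the ketone meets the alkyne, and the syn addition of carbon and hydrogen across the alkyne fixes the E geometry. The step needs regioselectivity, secured by the three-methylene tether because closure at the distal alkyne carbon would demand a trans-cycloheptene, and chemoselectivity over the chromone carbonyl, a vinylogous ester that cannot reach the alkyne, and over simple hydrosilylation, which the intramolecular coupling should outrun. The quaternary carbon beside the alkyne carries no hydrogen, so no allene can form, and its two methyl groups favour the folded conformer.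

Step 10
Reactants: 14 5,7-bis(benzyloxy)-2-[3,4-bis(benzyloxy)phenyl]-6-{(E)-[(2S)-2,6,6-trimethyl-2-(triethylsilyloxy)cyclohexylidene]methyl}-4H-chromen-4-one
Product: 15 5,7-bis(benzyloxy)-2-[3,4-bis(benzyloxy)phenyl]-6-{(E)-[(2S)-2-hydroxy-2,6,6-trimethylcyclohexylidene]methyl}-4H-chromen-4-one
Conditions: Bu4NF (1.5 equiv), THF, 0 °C to rt; chromatography on Et3N-deactivated silica
Reagents that add atoms: none
Why: Fluoride-mediated silyl ether cleavage frees the hydroxyl that must direct the next step, under basic conditions that should not ionize the acid-sensitive tertiary allylic alcohol.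

Step 11
Reactants: 15 5,7-bis(benzyloxy)-2-[3,4-bis(benzyloxy)phenyl]-6-{(E)-[(2S)-2-hydroxy-2,6,6-trimethylcyclohexylidene]methyl}-4H-chromen-4-one
Product: 16 5,7-bis(benzyloxy)-2-[3,4-bis(benzyloxy)phenyl]-6-{[(1S,2S)-2-hydroxy-2,6,6-trimethylcyclohexyl]methyl}-4H-chromen-4-one
Conditions: [Ir(cod)(PCy3)(py)]PF6 (10 mol %), H2 (1–4 atm), CH2Cl2, rt
Reagents that add atoms: none
Why: Hydroxyl-directed homogeneous hydrogenation: the cationic iridium centre binds the tertiary OH and the exocyclic alkene on the same face and adds H2 syn from that face, so the ring hydrogen ends up cis to OH and the arylmethyl group trans to it, which sets the second stereocenter as (S) without touching the benzyl ethers or the chromone.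

Step 12
Reactants: 16 5,7-bis(benzyloxy)-2-[3,4-bis(benzyloxy)phenyl]-6-{[(1S,2S)-2-hydroxy-2,6,6-trimethylcyclohexyl]methyl}-4H-chromen-4-one
Product: 17 2-(3,4-dihydroxyphenyl)-5,7-dihydroxy-6-{[(1S,2S)-2-hydroxy-2,6,6-trimethylcyclohexyl]methyl}-4H-chromen-4-one (CNP0257603.1)
Conditions: H2 (1 atm), 10% Pd/C, EtOAc/MeOH, rt
Reagents that add atoms: none
Why: Hydrogenolysis of the four benzyl aryl ethers over palladium under neutral conditions should release the target while leaving the tertiary alcohol, the flavone C2–C3 double bond and both stereocenters untouched.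

**Compound list**
1 | luteolin | O=c1cc(-c2ccc(O)c(O)c2)oc2cc(O)cc(O)c12 | starting material
2 | 7-(benzyloxy)-2-[3,4-bis(benzyloxy)phenyl]-5-hydroxy-4H-chromen-4-one | O=c1cc(-c2ccc(OCc3ccccc3)c(OCc3ccccc3)c2)oc2cc(OCc3ccccc3)cc(O)c12 | intermediate
3 | 7-(benzyloxy)-2-[3,4-bis(benzyloxy)phenyl]-5-hydroxy-6-iodo-4H-chromen-4-one | O=c1cc(-c2ccc(OCc3ccccc3)c(OCc3ccccc3)c2)oc2cc(OCc3ccccc3)c(I)c(O)c12 | intermediate
4 | 5,7-bis(benzyloxy)-2-[3,4-bis(benzyloxy)phenyl]-6-iodo-4H-chromen-4-one | O=c1cc(-c2ccc(OCc3ccccc3)c(OCc3ccccc3)c2)oc2cc(OCc3ccccc3)c(I)c(OCc3ccccc3)c12 | intermediate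
5 | isobutyronitrile | CC(C)C#N | starting material
6 | 2-(3-chloropropyl)-2-methyl-1,3-dioxolane | CC1(CCCCl)OCCO1 | starting material
7 | lithiated isobutyronitrile (not isolated) | CC(C)=C=N[Li] | intermediate
8 | 2,2-dimethyl-5-(2-methyl-1,3-dioxolan-2-yl)pentanenitrile | CC1(CCCC(C)(C)C#N)OCCO1 | intermediate
9 | N-(diisobutylaluminio) aldimine of 10 (not isolated) | CC(C)C[Al](CC(C)C)N=CC(C)(C)CCCC1(C)OCCO1 | intermediate
10 | 2,2-dimethyl-5-(2-methyl-1,3-dioxolan-2-yl)pentanal | CC1(CCCC(C)(C)C=O)OCCO1 | intermediate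
11 | 2-(4,4-dimethylhex-5-yn-1-yl)-2-methyl-1,3-dioxolane | CC1(CCCC(C)(C)C#C)OCCO1 | intermediate
12 | 5,7-bis(benzyloxy)-2-[3,4-bis(benzyloxy)phenyl]-6-[3,3-dimethyl-6-(2-methyl-1,3-dioxolan-2-yl)hex-1-yn-1-yl]-4H-chromen-4-one | CC1(CCCC(C)(C)C#Cc2c(OCc3ccccc3)cc3oc(-c4ccc(OCc5ccccc5)c(OCc5ccccc5)c4)cc(=O)c3c2OCc2ccccc2)OCCO1 | intermediate
13 | 5,7-bis(benzyloxy)-2-[3,4-bis(benzyloxy)phenyl]-6-(3,3-dimethyl-7-oxooct-1-yn-1-yl)-4H-chromen-4-one | CC(=O)CCCC(C)(C)C#Cc1c(OCc2ccccc2)cc2oc(-c3ccc(OCc4ccccc4)c(OCc4ccccc4)c3)cc(=O)c2c1OCc1ccccc1 | intermediate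
14 | 5,7-bis(benzyloxy)-2-[3,4-bis(benzyloxy)phenyl]-6-{(E)-[(2S)-2,6,6-trimethyl-2-(triethylsilyloxy)cyclohexylidene]methyl}-4H-chromen-4-one | CC1(C)CCC[C@](C)(O[Si](CC)(CC)CC)/C1=C/c1c(OCc2ccccc2)cc2oc(-c3ccc(OCc4ccccc4)c(OCc4ccccc4)c3)cc(=O)c2c1OCc1ccccc1 | intermediate
15 | 5,7-bis(benzyloxy)-2-[3,4-bis(benzyloxy)phenyl]-6-{(E)-[(2S)-2-hydroxy-2,6,6-trimethylcyclohexylidene]methyl}-4H-chromen-4-one | CC1(C)CCC[C@](C)(O)/C1=C/c1c(OCc2ccccc2)cc2oc(-c3ccc(OCc4ccccc4)c(OCc4ccccc4)c3)cc(=O)c2c1OCc1ccccc1 | intermediate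
16 | 5,7-bis(benzyloxy)-2-[3,4-bis(benzyloxy)phenyl]-6-{[(1S,2S)-2-hydroxy-2,6,6-trimethylcyclohexyl]methyl}-4H-chromen-4-one | CC1(C)CCC[C@](C)(O)[C@H]1Cc1c(OCc2ccccc2)cc2oc(-c3ccc(OCc4ccccc4)c(OCc4ccccc4)c3)cc(=O)c2c1OCc1ccccc1 | intermediate
17 | 2-(3,4-dihydroxyphenyl)-5,7-dihydroxy-6-{[(1S,2S)-2-hydroxy-2,6,6-trimethylcyclohexyl]methyl}-4H-chromen-4-one | CC1(C)CCC[C@](C)(O)[C@H]1Cc1c(O)cc2oc(-c3ccc(O)c(O)c3)cc(=O)c2c1O | target

**Step count and risks**

Total steps: 12. Longest linear sequence: 9 steps (steps 4–12, or steps 1–3 and 7–12).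

Steps most likely to fail:

1. Step 9. The oxidative cyclization may stall because the alkyne is flanked by a quaternary carbon and a 2,6-dioxygenated aryl ring; the chromone may also sequester zerovalent nickel, or the ligand may induce the carbinol centre poorly. The fallback sets out from aldehyde 10 and iodide 4 and comes back at 17, using an amine-catalysed aldol ring closure instead.
   - Aldehyde 10 would be homologated by a Wittig reaction with Ph3P=CHOMe (from [Ph3PCH2OMe]Cl and KN(SiMe3)2, THF) to enol ether F1.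
   - Aqueous HCl/THF would unmask both carbonyl groups to give keto aldehyde F2.
   - (S)-Proline (DMSO, rt) should effect the 6-enolexo aldolization to the trans aldol F3; the enamine/carboxylic acid transition state controls the ring CH centre, and the anti course known for enolexo aldolizations would place CHO trans to OH.
   - Silylation (Me3SiCl, imidazole, CH2Cl2) would give F4.
   - Iodide 4 would be converted by iodine–magnesium exchange (iPrMgCl·LiCl, THF, −40 °C) into arylmagnesium chloride F5, which would add to F4 to give carbinol F6 (either epimer at the new carbinol carbon is acceptable).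
   - Hydrogenolysis (H2, Pd/C, MeOH/EtOAc with a little AcOH) would remove the four benzyl groups, the doubly ortho-oxygenated benzylic hydroxyl and the trimethylsilyl group, arriving at 17.

2. Step 11. The hindered trisubstituted alkene may fail to bind iridium on the hydroxyl face (slow reduction, catalyst deactivation), and traces of acid from the catalyst may ionize the tertiary allylic alcohol. The fallback sets out from 15 and comes back at 16, delivering the ring hydrogen through a silicon tether.
   - Alcohol 15 would be silylated (Me2SiHCl, imidazole, DMF) to hydrosilyl ether F7.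
   - Platinum-catalysed intramolecular hydrosilylation (Pt2[(CH2=CHSiMe2)2O]3, toluene, 60 °C) would close oxasilolane F8 by syn addition of Si–H from the oxygen-bearing face, with silicon on the benzylic carbon and hydrogen on the ring carbon cis to oxygen.
   - Protodesilylation (Bu4NF, wet DMF, 80 °C) would cleave the benzylic C–Si and the Si–O bonds and give 16.

3. Step 7. Slow oxidative addition at the di-ortho-alkoxy aryl iodide may let copper-mediated homocoupling of the alkyne take over. The fallback sets out from 11 and 4 and comes back at 12.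
   - Alkyne 11 would be lithiated (n-BuLi, THF, −78 °C) and stannylated (Bu3SnCl) to alkynylstannane F9.
   - A copper-free Stille coupling of F9 with 4 (Pd(PPh3)4, toluene, 100 °C) would give 12.

**Further compounds**
F1 | step 9 | 2-(6-methoxy-4,4-dimethylhex-5-en-1-yl)-2-methyl-1,3-dioxolane (E/Z mixture) | COC=CC(C)(C)CCCC1(C)OCCO1
F2 | step 9 | 3,3-dimethyl-7-oxooctanal | CC(=O)CCCC(C)(C)CC=O
F3 | step 9 | (1S,2S)-2-hydroxy-2,6,6-trimethylcyclohexane-1-carbaldehyde | CC1(C)CCC[C@](C)(O)[C@H]1C=O
F4 | step 9 | (1S,2S)-2,6,6-trimethyl-2-(trimethylsilyloxy)cyclohexane-1-carbaldehyde | CC1(C)CCC[C@](C)(O[Si](C)(C)C)[C@H]1C=O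
F5 | step 9 | {5,7-bis(benzyloxy)-2-[3,4-bis(benzyloxy)phenyl]-4-oxo-4H-chromen-6-yl}magnesium chloride | Cl[Mg]c1c(OCc2ccccc2)cc2oc(-c3ccc(OCc4ccccc4)c(OCc4ccccc4)c3)cc(=O)c2c1OCc1ccccc1
F6 | step 9 | 5,7-bis(benzyloxy)-2-[3,4-bis(benzyloxy)phenyl]-6-{hydroxy[(1R,2S)-2,6,6-trimethyl-2-(trimethylsilyloxy)cyclohexyl]methyl}-4H-chromen-4-one (carbinol epimers) | CC1(C)CCC[C@](C)(O[Si](C)(C)C)[C@H]1C(O)c1c(OCc2ccccc2)cc2oc(-c3ccc(OCc4ccccc4)c(OCc4ccccc4)c3)cc(=O)c2c1OCc1ccccc1
F7 | step 11 | 5,7-bis(benzyloxy)-2-[3,4-bis(benzyloxy)phenyl]-6-{(E)-[(2S)-2-(dimethylsilyloxy)-2,6,6-trimethylcyclohexylidene]methyl}-4H-chromen-4-one | CC1(C)CCC[C@](C)(O[SiH](C)C)/C1=C/c1c(OCc2ccccc2)cc2oc(-c3ccc(OCc4ccccc4)c(OCc4ccccc4)c3)cc(=O)c2c1OCc1ccccc1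
F8 | step 11 | (3S,3aS,7aS)-3-{5,7-bis(benzyloxy)-2-[3,4-bis(benzyloxy)phenyl]-4-oxo-4H-chromen-6-yl}-2,2,4,4,7a-pentamethyloctahydro-2,1-benzoxasilole | CC1(C)CCC[C@]2(C)O[Si](C)(C)[C@H](c3c(OCc4ccccc4)cc4oc(-c5ccc(OCc6ccccc6)c(OCc6ccccc6)c5)cc(=O)c4c3OCc3ccccc3)[C@@H]12
F9 | step 7 | tributyl[3,3-dimethyl-6-(2-methyl-1,3-dioxolan-2-yl)hex-1-yn-1-yl]stannane | CCCC[Sn](CCCC)(CCCC)C#CC(C)(C)CCCC1(C)OCCO1
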